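**Selectivity constant.** The constant to read first is the selectivity factor: the rate of left-handed product over that of right-handed product at equal substrate concentrations. Each reading scatters by 0.3 percentage points, so it is taken from sums. The left-handed readings of the earlier runs add up to 25.4%, the right-handed ones to 5.50%, so the factor reads 4.62.

in all of them: precatalyst 0.33 mM
- eta: left-handed substrate 0.22 M; right-handed substrate 0.22 M; partner 0.46 M; protic impurity 0.022 M; run made earlier
- alpha: left-handed substrate 0.22 M; right-handed substrate 0.22 M; partner 0.73 M; protic impurity 0.022 M; run made earlier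
- epsilon: left-handed substrate 0.33 M; right-handed substrate 0.33 M; partner 0.33 M; protic impurity 0.022 M; run made earlier
- flask: left-handed substrate 0.22 M; right-handed substrate 0.22 M; partner 0.330 M; protic impurity 0.0220 M; time 2.5 min

| run | time / s | left-handed product / % | right-handed product / % |
|---|---|---|---|
| eta | 15.0 | 0.2 | 0 |
| eta | 30.0 | 0.9 | 0.7 |
| eta | 50.0 | 2.2 | 0.1 |
| eta | 60.0 | 2.1 | 0.4 |
| eta | 80.0 | 2.5 | 0.5 |
| eta | 90.0 | 3.0 | 1.6 |
| alpha | 10.0 | 0.4 | 0 |
| alpha | 20.0 | 0.5 | 0 |
| alpha | 30.0 | 0.6 | 0.4 |
| alpha | 50.0 | 1.0 | 0.1 |
| alpha | 60.0 | 2.8 | 0.1 |
| alpha | 90.0 | 3.7 | 1.2 |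
| epsilon | 10.0 | 0.1 | 0 |
| epsilon | 25.0 | 0.8 | 0.3 |
| epsilon | 40.0 | 0.6 | 0.1 |
| epsilon | 60.0 | 1.2 | 0 |
| epsilon | 90.0 | 2.8 | 0 |

(each reading ± 0.3 percentage points)

- free catalyst is single-handed; left-handed substrate and right-handed substrate are mirror images of each other, charged as a racemate, each of them at the stated concentration
- an excess is the difference of the two amounts in percent of their sum
- an excess is below zero if the other one leads

- excess of left-handed product over right-handed product in the product at 3.0 s
- excess of left-handed product over right-handed product in the product at 2.5 min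
- part of the left-handed substrate and right-handed substrate charged together that has reacted at 2.5 min

**Hand chain.** The reckoning here assumes that the rate ratio equals this factor times left-handed over right-handed substrate. At 3.0 s the reckoning takes the substrates at their charges, so the excess is (factor − 1)/(factor + 1), 64.4%. The two products together at the last eta and alpha readings average 4.75%, and a straight line, taken over to the flask as an estimate, carries that to 7.92% reacted at 2.5 min. With the starting left-handed share of product, 82.2%, the midway ratio is the factor times (1 − conversion × share)/(1 − conversion × other share). This gives an excess of 62.8%.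

**Weak link.** That pass used the starting share. Putting back the share from its own answer, 81.4%, gives 62.9%, which is the excess committed here for 2.5 min, with 7.92% reacted.

**The forecast.** It gives an excess of 65% at 3.0 s, an excess of 62% at 2.5 min and 10% reacted at 2.5 min: “Slight substrate depletion lowers the excess to about 62%”. Its conversion stands above the straight-line one here.

**The result.** The flask gives an excess of 63.0% at 3.0 s, an excess of 61.3% at 2.5 min and 6.25% reacted at 2.5 min.

    free catalyst + left-handed substrate ⇌ catalyst intermediate A (K = 6.30 M⁻¹, k = 4240 M⁻¹ s⁻¹)
    free catalyst + right-handed substrate ⇌ catalyst intermediate B (K = 3.00 M⁻¹, k = 699 M⁻¹ s⁻¹)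
    partner + catalyst intermediate A → free catalyst + left-handed product (k = 108 M⁻¹ s⁻¹)
    partner + catalyst intermediate B → free catalyst + right-handed product (k = 52.5 M⁻¹ s⁻¹)
    partner + protic impurity → quenched reagent (k = 0.971 M⁻¹ s⁻¹)
    2 partner → homo dimer (k = 0.0499 M⁻¹ s⁻¹)
    precatalyst → free catalyst (k = 0.00181 s⁻¹)

At 2.5 min the left-handed substrate in the flask keeps 90% of its charge and the right-handed substrate 98%. The factor at the flask's conversion gives a fall in excess of 1.2 points, and the flask falls 1.7 points.

**Neighbour flask.** A neighbour with 8.2 × 10⁻⁴ M of precatalyst has 13.1% reacted at 2.5 min, where the factor gives a fall of 2.7 points. The computed excess of that neighbour goes from 63.0% at 3.0 s to 59.8% at 2.5 min.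

The numbers in the tables were generated by integration with constants of no real substance; the scatter is artificial.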